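**Strategy.** The target is read as a Diels–Alder heterodimer of two antipodal 8-epi-xanthatin units, so one racemic monomer synthesis, resolved at the end, serves both halves. Everything rests on the seven-membered ring C1'/C5'–C10' of the spiro-lactone half. A dirhodium vinylcarbenoid, tethered as an ester to C14', cyclopropanates the (E,E)-diene, and the cis-divinylcyclopropane undergoes Cope ring expansion. This forms C10'–C1' and C6'–C7' in one operation and fixes the cis C7'/C10' relationship from alkene geometry. The precursor is an acyclic dienyl 2-diazobut-3-enoate; its ester oxygen is later excised so that C14' becomes the methyl group.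

Key step: step 7

Remarks on the chemistry (assumptions):
- Xanthane numbering is used for each C15 half: ring carbons C1, C5–C10; side chain C2–C3–C4(=O)–C15 on C1; C14 on C10; lactone carbons C11 (on C7), C12 (C=O), C13. Primes denote the epoxide (spiro-lactone) half; racemic intermediates are numbered without primes.
- As read from the SMILES, the hydroxylated half has the ring configuration of natural 8-epi-xanthatin (7R,8R,10S) and the epoxide half the antipodal one (7'S,8'S,10'R); both enantiomers of one monomer are therefore needed.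
- Compounds 12–25 are racemates; each is drawn as the enantiomer that becomes the hydroxylated (diene) half.

**Step 1**
Reactants: 1 (E)-pent-2-en-4-yn-1-ol
Product: 3 (2E,4E)-5-iodopenta-2,4-dien-1-ol, via dienylstannane 2 (not isolated)
Conditions: Bu3SnH, PdCl2(PPh3)2 (2 mol %), THF, 0 °C; then I2, CH2Cl2, 0 °C
Reagents that add atoms: iodine, [I][I]
Why: Palladium-catalysed syn-hydrostannation should place tin on the terminal alkyne carbon and iododestannylation proceeds with retention, so the (2E,4E) geometry that later dictates the cis C7/C10 relationship is fixed here.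

**Step 2**
Reactants: 3 (2E,4E)-5-iodopenta-2,4-dien-1-ol; 4 tert-butyl bromoacetate
Product: 6 tert-butyl (3E,5E)-7-hydroxyhepta-3,5-dienoate, via Reformatsky reagent 5 (not isolated)
Conditions: 4, Zn dust, Me3SiCl (cat.), THF, 40 °C; then 3, Pd(PPh3)4 (5 mol %), THF/DMPU, rt (excess 5)
Reagents that add atoms: none
Why: Negishi-type cross-coupling of the zinc ester enolate with the alkenyl iodide (oxidative addition and reductive elimination with retention of alkene geometry) should give the β,γ-unsaturated ester, the free alcohol only consuming one equivalent of 5 as its zinc alkoxide.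

**Step 3**
Reactants: 6 tert-butyl (3E,5E)-7-hydroxyhepta-3,5-dienoate; 7 2,2,6-trimethyl-4H-1,3-dioxin-4-one
Product: 8 tert-butyl (3E,5E)-7-(3-oxobutanoyloxy)hepta-3,5-dienoate
Conditions: toluene, 110 °C
Reagents that add atoms: none
Why: Thermal retro-[4+2] of the dioxinone releases acetylketene, which the primary alcohol traps under neutral conditions (acetoacetylation) without isomerising the skipped dienoate.

**Step 4**
Reactants: 8 tert-butyl (3E,5E)-7-(3-oxobutanoyloxy)hepta-3,5-dienoate
Product: 9 tert-butyl (3E,5E)-7-(2-diazo-3-oxobutanoyloxy)hepta-3,5-dienoate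
Conditions: 4-acetamidobenzenesulfonyl azide, Et3N, MeCN, 0 °C to rt
Reagents that add atoms: 4-acetamidobenzenesulfonyl azide, CC(=O)Nc1ccc(cc1)S(=O)(=O)N=[N+]=[N-]
Why: Regitz diazo transfer occurs at the 1,3-dicarbonyl methylene, the only position acidic enough for triethylamine, leaving the C11 methylene untouched.

**Step 5**
Reactants: 9 tert-butyl (3E,5E)-7-(2-diazo-3-oxobutanoyloxy)hepta-3,5-dienoate
Product: 10 tert-butyl (3E,5E)-7-(2-diazo-3-hydroxybutanoyloxy)hepta-3,5-dienoate
Conditions: NaBH4, MeOH, 0 °C
Reagents that add atoms: none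
Why: NaBH4 reduces the ketone of the α-diazo-β-keto ester while the diazo ester, the tert-butyl ester and the diene are untouched; the carbinol stereocentre is lost in step 6.

**Step 6**
Reactants: 10 tert-butyl (3E,5E)-7-(2-diazo-3-hydroxybutanoyloxy)hepta-3,5-dienoate
Product: 11 tert-butyl (3E,5E)-7-(2-diazobut-3-enoyloxy)hepta-3,5-dienoate
Conditions: POCl3, Et3N, CH2Cl2, 0 °C; used at once
Reagents that add atoms: none
Why: O-Phosphorylation and base-induced E2 elimination give the vinyldiazoacetate (the established acetoacetate route to 2-diazobut-3-enoates), which is carried on immediately to avoid pyrazole formation.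

**Step 7 (key step)**
Reactants: 11 tert-butyl (3E,5E)-7-(2-diazobut-3-enoyloxy)hepta-3,5-dienoate
Product: 13 rac-tert-butyl 2-[(3a,6-cis)-1-oxo-3,3a,6,7-tetrahydro-1H-cyclohepta[c]furan-6-yl]acetate, via cis-divinylcyclopropane 12 (not isolated)
Conditions: Rh2(OAc)4 (1 mol %), CH2Cl2, 40 °C, slow addition of 11; then toluene, 80 °C
Reagents that add atoms: none
Why: Rh2(OAc)4 converts the diazo ester into a rhodium vinylcarbenoid that cyclopropanates the proximal C9=C10 alkene intramolecularly (forming C1–C10 and C1–C9), and the resulting cis-divinylcyclopropane 12 undergoes a boat-type Cope rearrangement that forms C6–C7 and breaks C1–C9, so that C10–C1 and C6–C7 of the seven-membered carbocycle (C10'–C1' and C6'–C7' in the epoxide half) are made in one operation. The closest known reaction type is the tandem intramolecular cyclopropanation/Cope rearrangement of dienyl vinyldiazoacetates, a formal intramolecular [4+3] cycloaddition. The five-membered lactone closes by carbenoid addition to the tethered allylic alkene (3-oxabicyclo[3.1.0]hexanone mode), and the cycloheptadiene closes by [3,3]-sigmatropic ring expansion of the cyclopropane. C10 is set in the cyclopropanation, where the (E)-alkene places C14 (held in the lactone) anti to both vinyl groups, and C7 is set in the Cope step, where the (E)-substituent CH2CO2tBu lies outside the boat, so H7 and H10 end up cis; absolute configuration is deliberately not controlled because both antipodes are needed. The step needs site selectivity for the proximal alkene over the distal alkene and over C–H insertion, which the three-atom ester tether secures, and a cis-divinyl arrangement, which the E geometry of C9=C10 secures.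

**Step 8**
Reactants: 13 rac-tert-butyl 2-[(3a,6-cis)-1-oxo-3,3a,6,7-tetrahydro-1H-cyclohepta[c]furan-6-yl]acetate
Product: 14 rac-tert-butyl 2-[(3a,6-cis)-1-hydroxy-3,3a,6,7-tetrahydro-1H-cyclohepta[c]furan-6-yl]acetate (lactol)
Conditions: iBu2AlH (1.1 equiv), CH2Cl2, −78 °C; aq. KNaC4H4O6
Reagents that add atoms: none
Why: At −78 °C iBu2AlH should stop at the lactol of the conjugated lactone (1,2-reduction through a stable tetrahedral aluminate) while the hindered tert-butyl ester is not reduced.

**Step 9**
Reactants: 14 lactol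
Product: 15 rac-tert-butyl 2-[(1,4-cis)-4-(hydroxymethyl)-5-vinylcyclohepta-2,5-dien-1-yl]acetate
Conditions: Ph3PCH3Br, KN(SiMe3)2, THF, 0 °C to rt
Reagents that add atoms: methyltriphenylphosphonium bromide, C[P+](c1ccccc1)(c1ccccc1)c1ccccc1.[Br-]
Why: Wittig methylenation of the open hydroxy-enal form of the lactol gives the C5=C1–C2=C3 diene and releases the C14 hydroxyl, the former tether oxygen.

**Step 10**
Reactants: 15 rac-tert-butyl 2-[(1,4-cis)-4-(hydroxymethyl)-5-vinylcyclohepta-2,5-dien-1-yl]acetate
Product: 16 rac-tert-butyl 2-[(1,4-cis)-4-(iodomethyl)-5-vinylcyclohepta-2,5-dien-1-yl]acetate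
Conditions: I2, PPh3, imidazole, CH2Cl2, 0 °C
Reagents that add atoms: iodine, [I][I]
Why: Appel iodination of the primary alcohol (SN2 on the alkoxyphosphonium ion) prepares C14 for reduction to the methyl group.

**Step 11**
Reactants: 16 rac-tert-butyl 2-[(1,4-cis)-4-(iodomethyl)-5-vinylcyclohepta-2,5-dien-1-yl]acetate
Product: 19 rac-8-iodo-7-(iodomethyl)-6-vinyl-3,3a,4,7,8,8a-hexahydro-2H-cyclohepta[b]furan-2-one (cis-fused lactone; CH2I cis to the lactone oxygen; ring iodine trans to it), via silyl ester 17 (not isolated), via carboxylic acid 18 (not isolated)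
Conditions: Me3SiOTf, 2,6-lutidine, CH2Cl2, 0 °C; H2O; then I2, NaHCO3, MeCN/H2O, 0 °C, dark
Reagents that add atoms: iodine, [I][I]
Why: The silyl triflate cleaves the tert-butyl ester without a protic acid that would harm the diene, and kinetic iodolactonisation then closes the γ-lactone on the isolated C8=C9 alkene; the carboxylate tethered at C7 can only reach C8 on its own face, so C8–O is cis to C7–C11 and iodine enters C9 anti.

**Step 12**
Reactants: 19 rac-diiodo lactone
Product: 20 rac-(3aR*,7S*,8aR*)-7-methyl-6-vinyl-3,3a,4,7,8,8a-hexahydro-2H-cyclohepta[b]furan-2-one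
Conditions: Bu3SnH (2.5 equiv, 0.3 M), AIBN (cat.), benzene, 80 °C
Reagents that add atoms: none
Why: Radical chain reduction replaces both C–I bonds by C–H, giving the C14 methyl group and the C9 methylene; the high stannane concentration should outrun 3-exo rearrangement of the homoallylic C14 radical.

**Step 13**
Reactants: 20 rac-(3aR*,7S*,8aR*)-7-methyl-6-vinyl-3,3a,4,7,8,8a-hexahydro-2H-cyclohepta[b]furan-2-one
Product: 23 rac-(3aR*,7S*,8aR*)-7-methyl-3-methylidene-6-vinyl-3,3a,4,7,8,8a-hexahydro-2H-cyclohepta[b]furan-2-one, via Mannich base 21 (not isolated), via ammonium iodide 22 (not isolated)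
Conditions: LiN(iPr)2, THF, −78 °C; CH2=NMe2+ I−, −78 to 0 °C; MeI, MeOH, rt; aq. NaHCO3, CH2Cl2
Reagents that add atoms: N,N-dimethylmethyleneiminium iodide (Eschenmoser's salt), C=[N+](C)C.[I-]
Why: Aminomethylation of the lactone enolate followed by quaternisation and E1cB elimination installs the exocyclic C13 methylene (standard α-methylenation), the diene offering no competing acidic site.

**Step 14**
Reactants: 23 rac-methylene lactone diene; 24 but-3-en-2-one
Product: 25 rac-8-epi-xanthatin, rac-(3aR*,7S*,8aR*)-7-methyl-3-methylidene-6-[(E)-3-oxobut-1-enyl]-3,3a,4,7,8,8a-hexahydro-2H-cyclohepta[b]furan-2-one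
Conditions: 24 (5 equiv), second-generation Hoveyda–Grubbs catalyst [RuCl2(H2IMes)(=CH-C6H4-2-OiPr)] (5 mol %), CH2Cl2, 40 °C
Reagents that add atoms: none
Why: Olefin cross-metathesis of the terminal vinyl group with the enone should give the (E)-dienone, the electron-poor 1,1-disubstituted methylene lactone and the trisubstituted ring alkene being inert to the catalyst.

**Step 15**
Reactants: 25 rac-8-epi-xanthatin
Product: 26 (3aR,7S,8aR)-8-epi-xanthatin and 27 (3aS,7R,8aS)-8-epi-xanthatin
Conditions: preparative HPLC, amylose tris(3,5-dimethylphenylcarbamate) stationary phase, hexane/iPrOH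
Reagents that add atoms: none
Why: Chromatographic resolution on a chiral stationary phase delivers both antipodes, each of which is consumed (26 as the diene half, 27 as the dienophile half), the assignment to be made by comparing chiroptical data of 26 with natural 8-epi-xanthatin.

**Step 16**
Reactants: 27 (3aS,7R,8aS)-8-epi-xanthatin
Product: 28 (1R,5R,7S,8S,10R)-1,5-epoxy-1,5-dihydro derivative of 27 (epoxide oxygen anti to C14 and to the lactone)
Conditions: D-fructose-derived Shi ketone (30 mol %), KHSO5 (as 2KHSO5·KHSO4·K2SO4), K2CO3, Bu4NHSO4, MeCN/CH2(OMe)2/aq. buffer, 0 °C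
Reagents that add atoms: potassium peroxymonosulfate, [K+].[O-]S(=O)(=O)OO
Why: In the Shi epoxidation the electrophilic chiral dioxirane attacks only the electron-rich γ,δ-alkene C1=C5, and its spiro transition state should deliver oxygen to the face anti to C14 and the lactone, reinforcing the steric bias of the substrate and setting C1 and C5.

**Step 17**
Reactants: 26 (3aR,7S,8aR)-8-epi-xanthatin; 28 epoxide
Product: 29 Diels–Alder adduct (C5–C13' and C3–C11' bonds, C1=C2 alkene, H3 and H5 cis, spiro centre C11' as in the target)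
Conditions: 28 (3 equiv), toluene (2 M), BHT (cat.), 90 °C, 26 added in portions
Reagents that add atoms: none
Why: A thermal Diels–Alder reaction joins the s-cis diene C5=C1–C2=C3 of 26 to the exocyclic C11'=C13' of 28 with the orientation set by the largest orbital coefficients (C5 to the unsubstituted C13', C3 to C11'), and is expected to proceed through the exo-carbonyl transition state on the convex H7'/H8' face of the cis-fused lactone and on the diene face syn to C14 (C14 pseudo-axial to avoid A(1,3) strain with H2, ring carbons C7–C9 folded to the other face), which sets C5 and C11'; excess 28 suppresses self-dimerisation of 26, and the diene-face selectivity is the least secure element of the route.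

**Step 18**
Reactants: 29 Diels–Alder adduct
Product: 31 target CNP0177598.2, via hydroperoxide 30 (not isolated)
Conditions: O2 (1 atm), DBU (0.3 equiv), MeCN, 0 °C; then PPh3
Reagents that add atoms: dioxygen, O=O
Why: Base-mediated autoxidation of the β,γ-unsaturated ketone should have the extended enolate (C3 deprotonated) capture O2 at the γ-carbon C1 by axial attack anti to the pseudo-axial H5, as in the γ-oxygenation of β,γ-unsaturated 3-keto steroids, giving the tertiary hydroperoxide with the alkene moved into conjugation (C2=C3), which PPh3 reduces to the C1 alcohol.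

**Compound list**

1 | (E)-pent-2-en-4-yn-1-ol | OC/C=C/C#C | starting material
2 | (2E,4E)-5-(tributylstannyl)penta-2,4-dien-1-ol | OC/C=C/C=C/[Sn](CCCC)(CCCC)CCCC | intermediate
3 | (2E,4E)-5-iodopenta-2,4-dien-1-ol | OC/C=C/C=C/[I] | intermediate
4 | tert-butyl bromoacetate | CC(C)(C)OC(=O)CBr | starting material
5 | bromo(2-tert-butoxy-2-oxoethyl)zinc | CC(C)(C)OC(=O)C[Zn]Br | intermediate
6 | tert-butyl (3E,5E)-7-hydroxyhepta-3,5-dienoate | CC(C)(C)OC(=O)C/C=C/C=C/CO | intermediate
7 | 2,2,6-trimethyl-4H-1,3-dioxin-4-one | CC1=CC(=O)OC(C)(C)O1 | starting material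
8 | tert-butyl (3E,5E)-7-(3-oxobutanoyloxy)hepta-3,5-dienoate | CC(=O)CC(=O)OC/C=C/C=C/CC(=O)OC(C)(C)C | intermediate
9 | tert-butyl (3E,5E)-7-(2-diazo-3-oxobutanoyloxy)hepta-3,5-dienoate | CC(=O)C(=[N+]=[N-])C(=O)OC/C=C/C=C/CC(=O)OC(C)(C)C | intermediate
10 | tert-butyl (3E,5E)-7-(2-diazo-3-hydroxybutanoyloxy)hepta-3,5-dienoate (racemic carbinol) | CC(O)C(=[N+]=[N-])C(=O)OC/C=C/C=C/CC(=O)OC(C)(C)C | intermediate
11 | tert-butyl (3E,5E)-7-(2-diazobut-3-enoyloxy)hepta-3,5-dienoate | C=CC(=[N+]=[N-])C(=O)OC/C=C/C=C/CC(=O)OC(C)(C)C | intermediate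
12 | rac-tert-butyl (E)-4-(2-oxo-1-vinyl-3-oxabicyclo[3.1.0]hexan-6-yl)but-3-enoate (the two alkenyl groups cis on the cyclopropane) | C=C[C@]12C(=O)OC[C@H]1[C@@H]2/C=C/CC(=O)OC(C)(C)C | intermediate
13 | rac-tert-butyl 2-[(3a,6-cis)-1-oxo-3,3a,6,7-tetrahydro-1H-cyclohepta[c]furan-6-yl]acetate | O=C1OC[C@H]2C=C[C@@H](CC(=O)OC(C)(C)C)CC=C12 | intermediate
14 | rac-tert-butyl 2-[(3a,6-cis)-1-hydroxy-3,3a,6,7-tetrahydro-1H-cyclohepta[c]furan-6-yl]acetate (lactol, anomers) | OC1OC[C@H]2C=C[C@@H](CC(=O)OC(C)(C)C)CC=C12 | intermediate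
15 | rac-tert-butyl 2-[(1,4-cis)-4-(hydroxymethyl)-5-vinylcyclohepta-2,5-dien-1-yl]acetate | C=CC1=CC[C@H](CC(=O)OC(C)(C)C)C=C[C@@H]1CO | intermediate
16 | rac-tert-butyl 2-[(1,4-cis)-4-(iodomethyl)-5-vinylcyclohepta-2,5-dien-1-yl]acetate | C=CC1=CC[C@H](CC(=O)OC(C)(C)C)C=C[C@@H]1C[I] | intermediate
17 | rac-trimethylsilyl 2-[(1,4-cis)-4-(iodomethyl)-5-vinylcyclohepta-2,5-dien-1-yl]acetate | C=CC1=CC[C@H](CC(=O)O[Si](C)(C)C)C=C[C@@H]1C[I] | intermediate
18 | rac-2-[(1,4-cis)-4-(iodomethyl)-5-vinylcyclohepta-2,5-dien-1-yl]acetic acid | C=CC1=CC[C@H](CC(=O)O)C=C[C@@H]1C[I] | intermediate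
19 | rac-8-iodo-7-(iodomethyl)-6-vinyl-3,3a,4,7,8,8a-hexahydro-2H-cyclohepta[b]furan-2-one (cis-fused; CH2I cis to lactone O; ring iodine trans to it) | O=C1C[C@H]2CC=C(C=C)[C@@H](C[I])[C@H]([I])[C@H]2O1 | intermediate
20 | rac-(3aR*,7S*,8aR*)-7-methyl-6-vinyl-3,3a,4,7,8,8a-hexahydro-2H-cyclohepta[b]furan-2-one | O=C1C[C@H]2CC=C(C=C)[C@@H](C)C[C@H]2O1 | intermediate
21 | rac-3-(dimethylaminomethyl) derivative of 20 (CH2N cis to H-3a) | CN(C)C[C@H]1C(=O)O[C@@H]2C[C@H](C)C(C=C)=CC[C@H]12 | intermediate
22 | rac-trimethylammoniomethyl iodide derived from 21 | C[N+](C)(C)C[C@H]1C(=O)O[C@@H]2C[C@H](C)C(C=C)=CC[C@H]12.[I-] | intermediate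
23 | rac-(3aR*,7S*,8aR*)-7-methyl-3-methylidene-6-vinyl-3,3a,4,7,8,8a-hexahydro-2H-cyclohepta[b]furan-2-one | C=C1C(=O)O[C@@H]2C[C@H](C)C(C=C)=CC[C@H]12 | intermediate
24 | but-3-en-2-one (methyl vinyl ketone) | C=CC(C)=O | starting material
25 | rac-8-epi-xanthatin | C=C1C(=O)O[C@@H]2C[C@H](C)C(/C=C/C(C)=O)=CC[C@H]12 | intermediate
26 | (3aR,7S,8aR)-7-methyl-3-methylidene-6-[(E)-3-oxobut-1-enyl]-3,3a,4,7,8,8a-hexahydro-2H-cyclohepta[b]furan-2-one (8-epi-xanthatin) | C=C1C(=O)O[C@@H]2C[C@H](C)C(/C=C/C(C)=O)=CC[C@H]12 | intermediate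
27 | (3aS,7R,8aS)-enantiomer of 26 | C=C1C(=O)O[C@H]2C[C@@H](C)C(/C=C/C(C)=O)=CC[C@@H]12 | intermediate
28 | (1R,5R,7S,8S,10R)-1,5-epoxide of 27 (xanthane numbering; epoxide anti to C14 and lactone) | C=C1C(=O)O[C@H]2C[C@@H](C)[C@]3(/C=C/C(C)=O)O[C@@H]3C[C@@H]12 | intermediate
29 | Diels–Alder adduct of 26 and 28 (C5–C13' and C3–C11' bonds; C1=C2; H3/H5 cis) | C=C1C(=O)O[C@@H]2C[C@H](C)C3=C[C@H](C(C)=O)[C@]4(C[C@@H]3C[C@H]12)C(=O)O[C@H]1C[C@@H](C)[C@]2(/C=C/C(C)=O)O[C@@H]2C[C@H]14 | intermediate
30 | C1 hydroperoxide of the target skeleton (C2=C3 enone) | C=C1C(=O)O[C@@H]2C[C@H](C)[C@@]3(OO)C=C(C(C)=O)[C@]4(C[C@@H]3C[C@H]12)C(=O)O[C@H]1C[C@@H](C)[C@]2(/C=C/C(C)=O)O[C@@H]2C[C@H]14 | intermediate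
31 | CNP0177598.2, (1S,5S,7R,8R,10S,11'R,1'R,5'R,7'S,8'S,10'R) heterodimer | C=C1C(=O)O[C@@H]2C[C@H](C)[C@@]3(O)C=C(C(C)=O)[C@]4(C[C@@H]3C[C@H]12)C(=O)O[C@H]1C[C@@H](C)[C@]2(/C=C/C(C)=O)O[C@@H]2C[C@H]14 | target

**Totals.** Total step count: 18. Longest linear sequence: 18 steps (1 to 28, then steps 17 and 18).

**Steps most likely to fail**

Step 17. The diene unit 26 carries its own methylene lactone and may dimerise with itself faster than it meets 28, and the cross-cycloaddition of two electron-poor partners may be sluggish; diene-face selectivity may also erode. The fallback sets out from 26 and returns at 29. Dimethylamine (THF, 0 °C) should add only to the exocyclic methylene of 26 and give the amino lactone, the 13-dimethylamino-11,13-dihydro derivative F3 (H11 cis to H7 expected). F3 no longer contains a dienophile and can be heated with 28 at higher concentration to give the amine-masked cycloadduct F4. Quaternisation with MeI and elimination with aq. NaHCO3 restores the methylene group and gives 29.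

Step 18. Oxygen may be captured at C3 or on the wrong face of C1, or the base may simply move the alkene into conjugation without oxygenation and attack the methylene lactone. The fallback sets out from 29 and returns at 31 and replaces the radical-chain autoxidation by a two-electron oxidation of an isolated intermediate. tBuMe2SiOTf and Et3N (CH2Cl2, −78 °C) should convert the most acidic ketone into the extended silyl dienol ether F5. Dimethyldioxirane (acetone, −78 °C) then epoxidises its distal C1=C2 bond from the same axial direction (vinylogous Rubottom oxidation), and AcOH/H2O collapses the silyloxy epoxide to 31.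

Step 7. The vinyldiazo ester may electrocyclise to a pyrazole before it meets the catalyst, or the carbenoid may dimerise or react at its vinylogous terminus instead of cyclopropanating the (E)-alkene. The fallback sets out from 9 and returns at 13 and avoids the vinyldiazo compound. The stable acceptor/acceptor diazo ester 9 is cyclised with Rh2(OAc)4 (or Cu(acac)2, toluene, 100 °C) to the 1-acetylcyclopropane lactone F1. NaBH4 (MeOH, 0 °C) gives the carbinol F2, and syn-dehydration with the Burgess reagent (benzene, 50 °C) gives the cis-divinylcyclopropane 12, which rearranges on warming to 13.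

**Further compounds**

F1 | step 7 | rac-tert-butyl (E)-4-(1-acetyl-2-oxo-3-oxabicyclo[3.1.0]hexan-6-yl)but-3-enoate (acetyl and butenoate chain cis) | CC(=O)[C@]12C(=O)OC[C@H]1[C@@H]2/C=C/CC(=O)OC(C)(C)C
F2 | step 7 | rac-tert-butyl (E)-4-[1-(1-hydroxyethyl)-2-oxo-3-oxabicyclo[3.1.0]hexan-6-yl]but-3-enoate (carbinol epimers) | CC(O)[C@]12C(=O)OC[C@H]1[C@@H]2/C=C/CC(=O)OC(C)(C)C
F3 | step 17 | 13-dimethylamino-11,13-dihydro derivative of 26 (H11 cis to H7) | CN(C)C[C@@H]1C(=O)O[C@@H]2C[C@H](C)C(/C=C/C(C)=O)=CC[C@H]12
F4 | step 17 | Diels–Alder adduct of F3 and 28 (amine-masked 29) | CN(C)C[C@@H]1C(=O)O[C@@H]2C[C@H](C)C3=C[C@H](C(C)=O)[C@]4(C[C@@H]3C[C@H]12)C(=O)O[C@H]1C[C@@H](C)[C@]2(/C=C/C(C)=O)O[C@@H]2C[C@H]14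
F5 | step 18 | tert-butyldimethylsilyl dienol ether of 29 (C4(OSi)=C3–C2=C1) | C=C1C(=O)O[C@@H]2C[C@H](C)C3=C/C(=C(\C)O[Si](C)(C)C(C)(C)C)[C@]4(C[C@@H]3C[C@H]12)C(=O)O[C@H]1C[C@@H](C)[C@]2(/C=C/C(C)=O)O[C@@H]2C[C@H]14
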